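All runs stem from a simulated flask with constants of no real substance, and the scatter is random.

4 questions stand on this flask, and I answer them with one rule read from the runs.

the same everywhere: starting material 0.26 M
- Monday's: first nucleophile 0.40 equiv; second nucleophile 0.60 equiv; protic impurity 5.2 mM; run made earlier
- Wednesday's: first nucleophile 0.90 equiv; second nucleophile 0.60 equiv; protic impurity 5.2 mM; run made earlier
- Thursday's: first nucleophile 0.60 equiv; second nucleophile 0.90 equiv; protic impurity 5.2 mM; run made earlier
- flask: first nucleophile 0.600 equiv; second nucleophile 0.600 equiv; protic impurity 5.20 mM; time 1.0 h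

- Monday's (time / min: other capture product / %, target / %): 6.00: 1.2, 15.3; 15.0: 3.0, 26.5; 20.0: 3.4, 31.2; 30.0: 5.6, 35.5; 40.0: 7.3, 37.7; 50.0: 9.9, 39.1
- Wednesday's (time / min: other capture product / %, target / %): 4.00: 0, 15.6; 6.00: 0.8, 22.8; 8.00: 0.8, 27.9; 15.0: 1.8, 43.0; 20.0: 1.7, 51.8; 30.0: 3.4, 62.1; 50.0: 4.3, 71.9
- Thursday's (time / min: other capture product / %, target / %): 4.00: 1.0, 13.4; 12.0: 2.9, 30.5; 20.0: 5.0, 40.5; 30.0: 7.0, 48.5; 50.0: 10.5, 55.3

(scatter of a reading: 0.5 percentage points)

- ratio of other capture product to target at 40 s
- ratio of other capture product to target at 6.0 min
- ratio of other capture product to target at 1.0 h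
- which of other capture product and target there is more of at 1.0 h



Wednesday's target reaches 71.9%, more than the 0.60 equiv of second nucleophile, so I take target from the first nucleophile and other capture product from the second. Yet Monday looks contradictory: with one recipe, its ratio of other capture product to target reads 0.0784 at 6.00 min and 0.253 at 50.0 min. The preference seems to drift, unless it holds moment by moment and [first nucleophile] is what falls:

rate of other capture product / rate of target = κ [second nucleophile] / [first nucleophile]

Taking [second nucleophile] as its charge and integrating, with L the natural logarithm of first nucleophile charged over first nucleophile left: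

other capture product = κ × second charge × L

Thursday's last reading gives L = 2.55, hence κ, the selectivity factor, the preference for the second nucleophile per unit of concentration ratio:

κ = 0.0458

On Monday's last reading this κ gives 10.4% against 9.9% read, so the drift clears up. I take the pace from Thursday, which has the flask's first charge, with L growing evenly: one power of ten of first nucleophile per 45.2 min. At 1.0 h, L = 3.06, so my target is 57.2% and my other capture product 8.40%. My ratios are:

0.0466, 0.0532, 0.147

The forecast says 0.051, 0.06 and 0.146, with target ahead, from a rule that “fits all three runs, including Monday's late rise”.

The flask gives 0.0482, 0.0560 and 0.141, with target ahead.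

    first nucleophile + intermediate → target (k = 110 L mol⁻¹ min⁻¹)
    second nucleophile + intermediate → other capture product (k = 5.20 L mol⁻¹ min⁻¹)
    starting material + protic impurity → quenched substrate (k = 95.0 L mol⁻¹ min⁻¹)
    starting material ⇌ intermediate (K = 0.00500, k = 0.0740 min⁻¹)

At 1.0 h the flask holds 57.2% target and 8.09% other capture product, with 4.7% of the first nucleophile's charge left. Put into the rule, that remainder gives 8.42% other capture product. A neighbour flask, the same but with 0.150 equiv of first nucleophile, keeps 0.240% of that charge, and the rule gives it 16.6% other capture product. That flask ends with 14.9% other capture product, 15.0% target and a ratio of 0.995.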